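**Plan**

1. Numbering used below: decalin as in labdanes (C10 = methyl-bearing ring-fusion carbon, C5 = ring-fusion CH, C4 = CMe2, C8=C9 = ring alkene), chain C11–C16, butenolide on C16.
2. Retrosynthesis: first the C12–C13 bond (sp3–sp2 Negishi coupling) to bromide 15 and vinyl iodide 25; then, in ring A of 15, C1–C2 and C4–C5 together; last the C10–CH3 bond.
3. Forward: ring B comes from 2,3-dimethylbenzoic acid by Birch reductive methylation (C8=C9, its methyl and the C11–C12 arm are already in place), ring A is annulated in one operation, and the chain is joined last.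
4. Enabling feature: after oxidation at C7, ring B is a cross-conjugated dienone in which C5 is the free β-carbon and C1 is a neopentyl tosylate on quaternary C10. C1–C10–C5 is thus a 1,3-bis-electrophile that takes up the two α-carbons of 3-methylbutan-2-one (C2 and C4); C3=O and C7=O are helpers, removed later as dithiolanes.
5. Stereochemistry: C10 from the prolinol-ether auxiliary in the Birch alkylation, C5 from C10 during the annulation (trans fusion), C16 from a chiral phosphoric acid propargylation, the alkene geometry from a syn-hydrostannation.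

Key step: step 8

Remark 1: the (S)-2-(methoxymethyl)pyrrolidine amide is assumed to direct methylation of the Birch enolate to the face that gives (S)-C10 as drawn in 6; if the sense is the opposite, the (R)-amine is used and nothing else changes.
Remark 2: (R)-TRIP is assumed to deliver the (R)-carbinol 17; otherwise its enantiomer is used.

**Route**

Step 1
Reactants: 1 2,3-dimethylbenzoic acid
Product: 3 5-methylisochroman-1-one, via hydroxy acid 2 (not isolated)
Conditions: LiN(iPr)2 (2.2 equiv), THF, −78 → 0 °C; (CH2O)n; then aq. HCl, rt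
Reagents that add atoms: formaldehyde (as paraformaldehyde), C=O
Why: Carboxylate-directed lateral lithiation (dianion) occurs only at the ortho methyl, the benzylic anion adds to formaldehyde and acid closes the six-membered lactone (lateral metalation–hydroxymethylation, then lactonization).

Step 2
Reactants: 3 5-methylisochroman-1-one
Product: 4 (S)-[2-(2-hydroxyethyl)-3-methylphenyl][2-(methoxymethyl)pyrrolidin-1-yl]methanone
Conditions: AlMe3, (S)-2-(methoxymethyl)pyrrolidine, toluene, 0 → 60 °C
Reagents that add atoms: (S)-2-(methoxymethyl)pyrrolidine, COC[C@@H]1CCCN1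
Why: AlMe3-mediated aminolysis of the lactone (Weinreb-type amidation) installs the chiral amide and frees the primary alcohol.

Step 3
Reactants: 4 hydroxy amide
Product: 5 (S)-{2-[2-(tert-butyldimethylsilyloxy)ethyl]-3-methylphenyl}[2-(methoxymethyl)pyrrolidin-1-yl]methanone
Conditions: TBSCl, imidazole, DMF, rt
Reagents that add atoms: tert-butyldimethylsilyl chloride, CC(C)(C)[Si](C)(C)Cl
Why: Routine silylation of the primary alcohol so that it survives the dissolving-metal and base steps.

Step 4
Reactants: 5 silyl ether amide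
Product: 6 {(1S)-2-[2-(tert-butyldimethylsilyloxy)ethyl]-1,3-dimethylcyclohexa-2,5-dien-1-yl}[(2S)-2-(methoxymethyl)pyrrolidin-1-yl]methanone
Conditions: K (2.2 equiv), NH3(l)/THF, t-BuOH (1 equiv), −78 °C; piperylene; MeI, −78 °C
Reagents that add atoms: iodomethane, C[I]
Why: Birch reduction of the benzamide gives the 1,4-dihydro amide enolate with both alkyl groups kept on the C8=C9 double bond, and iodomethane alkylates the ipso carbon on the face left open by the potassium-chelated methoxymethyl arm, which sets C10 (auxiliary-controlled Birch reductive alkylation).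

Step 5
Reactants: 6 diene amide
Product: 7 {(1S)-2-[2-(tert-butyldimethylsilyloxy)ethyl]-1,3-dimethylcyclohexa-2,5-dien-1-yl}methanol
Conditions: LiH2NBH3 (from H3N·BH3 and n-BuLi), THF, 0 → 23 °C; aqueous work-up
Reagents that add atoms: none
Why: Lithium amidotrihydroborate reduces tertiary amides, α-quaternary ones included, to primary alcohols with loss of the amine and does not touch the skipped diene or the silyl ether (amide reduction).

Step 6
Reactants: 7 diene alcohol
Product: 8 {(1S)-2-[2-(tert-butyldimethylsilyloxy)ethyl]-1,3-dimethylcyclohexa-2,5-dien-1-yl}methyl 4-methylbenzenesulfonate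
Conditions: TsCl, pyridine, DMAP (cat.), CH2Cl2, 0 °C → rt
Reagents that add atoms: 4-methylbenzenesulfonyl chloride, Cc1ccc(cc1)S(=O)(=O)Cl
Why: Sulfonylation of the neopentyl alcohol gives a leaving group that cannot eliminate (no β-hydrogen) and is inert to external nucleophiles.

Step 7
Reactants: 8 diene tosylate
Product: 9 {(1S)-2-[2-(tert-butyldimethylsilyloxy)ethyl]-1,3-dimethyl-4-oxocyclohexa-2,5-dien-1-yl}methyl 4-methylbenzenesulfonate
Conditions: Rh2(cap)4 (1 mol %), t-BuOOH (5 equiv), K2CO3, CH2Cl2, rt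
Reagents that add atoms: tert-butyl hydroperoxide, CC(C)(C)OO
Why: Catalytic allylic oxidation attacks the doubly allylic C7 methylene fastest and stops at the cross-conjugated dienone, because quaternary C10 blocks aromatization.

Step 8
Reactants: 9 dienone tosylate; 10 3-methylbutan-2-one
Product: 12 (4aR,8aS)-1-[2-(tert-butyldimethylsilyloxy)ethyl]-2,5,5,8a-tetramethyl-4a,5,8,8a-tetrahydronaphthalene-3,6(4H,7H)-dione (trans-fused), via Michael adduct keto tosylate 11 (not isolated)
Conditions: KOtBu (1.5 equiv), t-BuOH/THF, 0 → 60 °C (10 in threefold excess)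
Reagents that add atoms: none
Why: KOtBu equilibrates the enolates of 10; the more substituted enolate carbon (future C4) adds reversibly to C5, the β-carbon of the unsubstituted arm of the cross-conjugated dienone (the C8=C9 arm is tetrasubstituted and inert), and after proton transfer the methyl-ketone enolate carbon (future C2) displaces the neopentyl tosylate at C1 irreversibly. The closest known reactions are the Michael–Claisen annulation of the same ketone with acrylates to 4,4-dimethylcyclohexane-1,3-dione and Michael-initiated ring closures of ketone enolates onto ω-sulfonates (α,α′-annulation). Ring A closes in the 6-(enolendo)-exo-tet mode, which favours C- over O-alkylation. C5 is controlled by C10: the enolate should approach anti to the larger CH2OTs group, and because the Michael step is reversible the material can drain through the chair-like closure that places C1 and C4 both equatorial on ring B, which is the trans-decalin. The step needs regioselectivity between the two α-carbons of 10 (only the C4 adduct can close a six-membered ring, the C2 adduct reverts) and chemoselectivity between the two dienone arms (secured by the substituents on C8 and C9).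

Step 9
Reactants: 12 enedione
Product: 13 bis(1,3-dithiolane) of 12 (both carbonyl carbons spiro-dithioketalized, ring fusion unchanged)
Conditions: HS(CH2)2SH, Zn(OTf)2 (cat.), CH2Cl2, rt
Reagents that add atoms: ethane-1,2-dithiol, SCCS
Why: Lewis acid-catalysed dithioketalization of both ketones; conjugate thiol addition is blocked by the fully substituted β-carbon C9 and the mild catalyst spares the silyl ether.

Step 10
Reactants: 13 bis(dithiolane)
Product: 14 tert-butyldimethyl{2-[(4aS,8aS)-2,5,5,8a-tetramethyl-3,4,4a,5,6,7,8,8a-octahydronaphthalen-1-yl]ethoxy}silane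
Conditions: Raney Ni (W-2, acetone-deactivated), EtOH, 60 °C
Reagents that add atoms: none
Why: Mozingo desulfurization replaces both dithioketal carbons by CH2, and the hindered tetrasubstituted C8=C9 bond is expected to stay in place and unreduced.

Step 11
Reactants: 14 silyl ether
Product: 15 (4aS,8aS)-1-(2-bromoethyl)-2,5,5,8a-tetramethyl-3,4,4a,5,6,7,8,8a-octahydronaphthalene
Conditions: Ph3PBr2, CH2Cl2, rt
Reagents that add atoms: dibromotriphenylphosphorane, BrP(Br)(c1ccccc1)(c1ccccc1)c1ccccc1
Why: Dibromotriphenylphosphorane converts primary silyl ethers directly into bromides through a silyloxyphosphonium ion (Appel-type substitution), so no separate desilylation is needed.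

Step 12
Reactants: 16 furan-3-carbaldehyde
Product: 17 (R)-1-(furan-3-yl)but-3-yn-1-ol
Conditions: allenylboronic acid pinacol ester, (R)-TRIP [(R)-3,3′-bis(2,4,6-triisopropylphenyl)-1,1′-binaphthyl-2,2′-diyl hydrogen phosphate] (5 mol %), toluene, −20 °C
Reagents that add atoms: 4,4,5,5-tetramethyl-2-(propa-1,2-dien-1-yl)-1,3,2-dioxaborolane, C=C=CB1OC(C)(C)C(C)(C)O1
Why: Brønsted acid-catalysed propargylboration proceeds through a closed six-membered transition state with allenyl-to-propargyl transposition, and the chiral phosphate differentiates the aldehyde faces, which sets the C16 carbinol.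

Step 13
Reactants: 17 homopropargylic alcohol
Product: 18 (R)-tert-butyl{[1-(furan-3-yl)but-3-yn-1-yl]oxy}dimethylsilane
Conditions: TBSCl, imidazole, DMF, rt
Reagents that add atoms: tert-butyldimethylsilyl chloride, CC(C)(C)[Si](C)(C)Cl
Why: Routine silylation of the secondary alcohol before the organolithium step.

Step 14
Reactants: 18 silyl ether alkyne
Product: 19 (R)-5-(tert-butyldimethylsilyloxy)-5-(furan-3-yl)pent-2-yn-1-ol
Conditions: n-BuLi, THF, −78 °C; (CH2O)n, −78 °C → rt
Reagents that add atoms: formaldehyde (as paraformaldehyde), C=O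
Why: The alkyne CH is far more acidic than the furan CH, so the lithium acetylide forms selectively and adds to formaldehyde (acetylide hydroxymethylation).

Step 15
Reactants: 19 propargylic alcohol
Product: 20 (R,E)-5-(tert-butyldimethylsilyloxy)-5-(furan-3-yl)-2-(tributylstannyl)pent-2-en-1-ol
Conditions: Bu3SnH, PdCl2(PPh3)2 (2 mol %), THF, 0 °C
Reagents that add atoms: tributyltin hydride, CCCC[SnH](CCCC)CCCC
Why: Pd-catalysed hydrostannation is a syn addition and the free propargylic hydroxyl should steer tin to the adjacent alkyne carbon, so H and Sn end up cis, which fixes the geometry of the later trisubstituted alkene.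

Step 16
Reactants: 20 vinylstannane
Product: 21 (R,E)-5-(tert-butyldimethylsilyloxy)-5-(furan-3-yl)-2-iodopent-2-en-1-ol
Conditions: iodine, CH2Cl2, 0 °C
Reagents that add atoms: iodine, [I][I]
Why: Iododestannylation takes place with retention of the alkene geometry.

Step 17
Reactants: 21 iodo allylic alcohol
Product: 22 (R,E)-3-[1,5-bis(tert-butyldimethylsilyloxy)-4-iodopent-3-en-1-yl]furan
Conditions: TBSCl, imidazole, DMF, rt
Reagents that add atoms: tert-butyldimethylsilyl chloride, CC(C)(C)[Si](C)(C)Cl
Why: Routine silylation of the primary allylic alcohol.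

Step 18
Reactants: 22 furan
Product: 23 4-[(R,E)-1,5-bis(tert-butyldimethylsilyloxy)-4-iodopent-3-en-1-yl]-5-hydroxyfuran-2(5H)-one (lactol epimers)
Conditions: O2, hν (visible), tetraphenylporphyrin (cat.), iPr2NEt, CH2Cl2, −78 °C
Reagents that add atoms: oxygen, O=O
Why: Singlet oxygen adds across the furan in a [4+2] cycloaddition and the hindered amine removes the less hindered endoperoxide proton (Kornblum–DeLaMare-type fragmentation), so the carbonyl forms remote from the substituent and the lactol carbon next to it; the iodoalkene is too electron-poor for an ene reaction.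

Step 19
Reactants: 23 hydroxybutenolide
Product: 25 (R,E)-4-[1,5-bis(tert-butyldimethylsilyloxy)-4-iodopent-3-en-1-yl]furan-2(5H)-one, via hydroxy acid 24 (not isolated)
Conditions: NaBH4, EtOH/THF, 0 °C; then aq. HCl
Reagents that add atoms: none
Why: Borohydride reduces the aldehyde of the ring-opened formylacrylate tautomer and the resulting hydroxy acid, with CH2OH and CO2H cis, lactonizes on acidification (lactol reduction–lactonization).

Step 20
Reactants: 15 bromide; 25 vinyl iodide
Product: 27 (R)-4-{(Z)-1-(tert-butyldimethylsilyloxy)-4-[(tert-butyldimethylsilyloxy)methyl]-6-[(4aS,8aS)-2,5,5,8a-tetramethyl-3,4,4a,5,6,7,8,8a-octahydronaphthalen-1-yl]hex-3-en-1-yl}furan-2(5H)-one, via alkylzinc bromide 26 (not isolated)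
Conditions: Zn dust, LiCl, THF, 50 °C; then 25, Pd(OAc)2 (2 mol %), SPhos (4 mol %), THF, rt
Reagents that add atoms: none
Why: LiCl-promoted zinc insertion gives the primary alkylzinc, which undergoes Negishi sp3–sp2 coupling with retention of the vinyl iodide geometry; lactone and silyl ethers are inert to the organozinc.

Step 21
Reactants: 27 bis-silyl ether
Product: 28 (R)-4-{(Z)-1-hydroxy-4-(hydroxymethyl)-6-[(4aS,8aS)-2,5,5,8a-tetramethyl-3,4,4a,5,6,7,8,8a-octahydronaphthalen-1-yl]hex-3-en-1-yl}furan-2(5H)-one (target)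
Conditions: HF·pyridine, pyridine/THF, 0 °C → rt
Reagents that add atoms: none
Why: Buffered HF cleaves both silyl ethers without the basic conditions that would isomerize or open the butenolide (fluoride desilylation).

**Compound list**

1 | 2,3-dimethylbenzoic acid | Cc1cccc(C(=O)O)c1C | starting material
2 | 2-(2-hydroxyethyl)-3-methylbenzoic acid | Cc1cccc(C(=O)O)c1CCO | intermediate
3 | 5-methylisochroman-1-one | Cc1cccc2C(=O)OCCc12 | intermediate
4 | (S)-[2-(2-hydroxyethyl)-3-methylphenyl][2-(methoxymethyl)pyrrolidin-1-yl]methanone | COC[C@@H]1CCCN1C(=O)c1cccc(C)c1CCO | intermediate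
5 | (S)-{2-[2-(tert-butyldimethylsilyloxy)ethyl]-3-methylphenyl}[2-(methoxymethyl)pyrrolidin-1-yl]methanone | COC[C@@H]1CCCN1C(=O)c1cccc(C)c1CCO[Si](C)(C)C(C)(C)C | intermediate
6 | {(1S)-2-[2-(tert-butyldimethylsilyloxy)ethyl]-1,3-dimethylcyclohexa-2,5-dien-1-yl}[(2S)-2-(methoxymethyl)pyrrolidin-1-yl]methanone | CC1=C(CCO[Si](C)(C)C(C)(C)C)[C@@](C)(C(=O)N2CCC[C@H]2COC)C=CC1 | intermediate
7 | {(1S)-2-[2-(tert-butyldimethylsilyloxy)ethyl]-1,3-dimethylcyclohexa-2,5-dien-1-yl}methanol | CC1=C(CCO[Si](C)(C)C(C)(C)C)[C@@](C)(CO)C=CC1 | intermediate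
8 | {(1S)-2-[2-(tert-butyldimethylsilyloxy)ethyl]-1,3-dimethylcyclohexa-2,5-dien-1-yl}methyl 4-methylbenzenesulfonate | CC1=C(CCO[Si](C)(C)C(C)(C)C)[C@@](C)(COS(=O)(=O)c2ccc(C)cc2)C=CC1 | intermediate
9 | {(1S)-2-[2-(tert-butyldimethylsilyloxy)ethyl]-1,3-dimethyl-4-oxocyclohexa-2,5-dien-1-yl}methyl 4-methylbenzenesulfonate | CC1=C(CCO[Si](C)(C)C(C)(C)C)[C@@](C)(COS(=O)(=O)c2ccc(C)cc2)C=CC1=O | intermediate
10 | 3-methylbutan-2-one | CC(C)C(C)=O | starting material
11 | {(1S,6R)-2-[2-(tert-butyldimethylsilyloxy)ethyl]-1,3-dimethyl-6-(2-methyl-3-oxobutan-2-yl)-4-oxocyclohex-2-en-1-yl}methyl 4-methylbenzenesulfonate | CC1=C(CCO[Si](C)(C)C(C)(C)C)[C@@](C)(COS(=O)(=O)c2ccc(C)cc2)[C@@H](CC1=O)C(C)(C)C(C)=O | intermediate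
12 | (4aR,8aS)-1-[2-(tert-butyldimethylsilyloxy)ethyl]-2,5,5,8a-tetramethyl-4a,5,8,8a-tetrahydronaphthalene-3,6(4H,7H)-dione | CC1=C(CCO[Si](C)(C)C(C)(C)C)[C@@]2(C)CCC(=O)C(C)(C)[C@@H]2CC1=O | intermediate
13 | bis(1,3-dithiolane) of 12 at both carbonyl carbons | CC1=C(CCO[Si](C)(C)C(C)(C)C)[C@@]2(C)CCC3(SCCS3)C(C)(C)[C@@H]2CC14SCCS4 | intermediate
14 | tert-butyldimethyl{2-[(4aS,8aS)-2,5,5,8a-tetramethyl-3,4,4a,5,6,7,8,8a-octahydronaphthalen-1-yl]ethoxy}silane | CC1=C(CCO[Si](C)(C)C(C)(C)C)[C@@]2(C)CCCC(C)(C)[C@@H]2CC1 | intermediate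
15 | (4aS,8aS)-1-(2-bromoethyl)-2,5,5,8a-tetramethyl-3,4,4a,5,6,7,8,8a-octahydronaphthalene | CC1=C(CCBr)[C@@]2(C)CCCC(C)(C)[C@@H]2CC1 | intermediate
16 | furan-3-carbaldehyde | O=Cc1ccoc1 | starting material
17 | (R)-1-(furan-3-yl)but-3-yn-1-ol | C#CC[C@@H](O)c1ccoc1 | intermediate
18 | (R)-tert-butyl{[1-(furan-3-yl)but-3-yn-1-yl]oxy}dimethylsilane | C#CC[C@@H](O[Si](C)(C)C(C)(C)C)c1ccoc1 | intermediate
19 | (R)-5-(tert-butyldimethylsilyloxy)-5-(furan-3-yl)pent-2-yn-1-ol | OCC#CC[C@@H](O[Si](C)(C)C(C)(C)C)c1ccoc1 | intermediate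
20 | (R,E)-5-(tert-butyldimethylsilyloxy)-5-(furan-3-yl)-2-(tributylstannyl)pent-2-en-1-ol | CCCC[Sn](CCCC)(CCCC)/C(=C/C[C@@H](O[Si](C)(C)C(C)(C)C)c1ccoc1)CO | intermediate
21 | (R,E)-5-(tert-butyldimethylsilyloxy)-5-(furan-3-yl)-2-iodopent-2-en-1-ol | I/C(=C/C[C@@H](O[Si](C)(C)C(C)(C)C)c1ccoc1)CO | intermediate
22 | (R,E)-3-[1,5-bis(tert-butyldimethylsilyloxy)-4-iodopent-3-en-1-yl]furan | I/C(=C/C[C@@H](O[Si](C)(C)C(C)(C)C)c1ccoc1)CO[Si](C)(C)C(C)(C)C | intermediate
23 | 4-[(R,E)-1,5-bis(tert-butyldimethylsilyloxy)-4-iodopent-3-en-1-yl]-5-hydroxyfuran-2(5H)-one | I/C(=C/C[C@@H](O[Si](C)(C)C(C)(C)C)C1=CC(=O)OC1O)CO[Si](C)(C)C(C)(C)C | intermediate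
24 | (2E,4R,6E)-4,8-bis(tert-butyldimethylsilyloxy)-3-(hydroxymethyl)-7-iodoocta-2,6-dienoic acid | I/C(=C/C[C@@H](O[Si](C)(C)C(C)(C)C)/C(CO)=C/C(=O)O)CO[Si](C)(C)C(C)(C)C | intermediate
25 | (R,E)-4-[1,5-bis(tert-butyldimethylsilyloxy)-4-iodopent-3-en-1-yl]furan-2(5H)-one | I/C(=C/C[C@@H](O[Si](C)(C)C(C)(C)C)C1=CC(=O)OC1)CO[Si](C)(C)C(C)(C)C | intermediate
26 | {2-[(4aS,8aS)-2,5,5,8a-tetramethyl-3,4,4a,5,6,7,8,8a-octahydronaphthalen-1-yl]ethyl}zinc bromide | CC1=C(CC[Zn]Br)[C@@]2(C)CCCC(C)(C)[C@@H]2CC1 | intermediate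
27 | (R)-4-{(Z)-1-(tert-butyldimethylsilyloxy)-4-[(tert-butyldimethylsilyloxy)methyl]-6-[(4aS,8aS)-2,5,5,8a-tetramethyl-3,4,4a,5,6,7,8,8a-octahydronaphthalen-1-yl]hex-3-en-1-yl}furan-2(5H)-one | CC1=C(CC/C(=C/C[C@@H](O[Si](C)(C)C(C)(C)C)C2=CC(=O)OC2)CO[Si](C)(C)C(C)(C)C)[C@@]2(C)CCCC(C)(C)[C@@H]2CC1 | intermediate
28 | (R)-4-{(Z)-1-hydroxy-4-(hydroxymethyl)-6-[(4aS,8aS)-2,5,5,8a-tetramethyl-3,4,4a,5,6,7,8,8a-octahydronaphthalen-1-yl]hex-3-en-1-yl}furan-2(5H)-one | CC1=C(CC/C(=C/C[C@@H](O)C2=CC(=O)OC2)CO)[C@@]2(C)CCCC(C)(C)[C@@H]2CC1 | target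

**Count and risks**

Total steps: 21. Longest linear sequence: 13 (steps 1 to 11, 20 and 21).

Most likely to fail:

- **Step 8.** The addition of a fully substituted enolate carbon next to quaternary C10 may stall or revert before ring closure, O-alkylation may compete in the closure, and the facial selectivity at C5 may be low.

- **Step 5.** Reduction of the very hindered tertiary amide may be incomplete, or carbon–oxygen instead of carbon–nitrogen cleavage may give the amine. The fallback sets out from 6 and comes back at 7; it removes the auxiliary by neighbouring-group lactonization instead of reduction. TsOH in wet THF at 50 °C removes the silyl group, and the freed hydroxyl expels the amine to give the bicyclic lactone F1. LiAlH4 opens it to the diol F2. Silylation with one equivalent of TBSCl at −20 °C goes to the unhindered primary hydroxyl and returns 7.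

- **Step 15.** Tin may be delivered to the wrong alkyne carbon (poor regioselectivity). The fallback sets out from 18 and comes back at 21; it uses an ester instead of a hydroxyl to direct the tin. Deprotonation of 18 (n-BuLi) and acylation with methyl chloroformate gives the ynoate F3. Pd(PPh3)4-catalysed syn-hydrostannation, which places tin reliably α to the ester, gives the stannyl enoate F4. Iodine gives the iodo enoate F5, and reduction with iBu2AlH returns 21.

**Further compounds**

F1 | step 5 | (S)-5,8a-dimethyl-3,4,6,8a-tetrahydro-1H-isochromen-1-one | CC1=C2CCOC(=O)[C@@]2(C)C=CC1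
F2 | step 5 | {(1S)-2-(2-hydroxyethyl)-1,3-dimethylcyclohexa-2,5-dien-1-yl}methanol | CC1=C(CCO)[C@@](C)(CO)C=CC1
F3 | step 15 | methyl (R)-5-(tert-butyldimethylsilyloxy)-5-(furan-3-yl)pent-2-ynoate | COC(=O)C#CC[C@@H](O[Si](C)(C)C(C)(C)C)c1ccoc1
F4 | step 15 | methyl (R,E)-5-(tert-butyldimethylsilyloxy)-5-(furan-3-yl)-2-(tributylstannyl)pent-2-enoate | CCCC[Sn](CCCC)(CCCC)/C(=C/C[C@@H](O[Si](C)(C)C(C)(C)C)c1ccoc1)C(=O)OC
F5 | step 15 | methyl (R,E)-5-(tert-butyldimethylsilyloxy)-5-(furan-3-yl)-2-iodopent-2-enoate | I/C(=C/C[C@@H](O[Si](C)(C)C(C)(C)C)c1ccoc1)C(=O)OC
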